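In every flask here G goes to L faster than to G.E, so reckon G.E as a small correction to a large pool of G, L and E.L.

| flask | G | E | time |
|---|---|---|---|
| north-west | 0.20 M | 0.500 M | 12 min |
| south | 0.20 M | 0.650 M | 12 min |
| south-east | 0.20 M | 0.850 M | 12 min |

    G + E ⇌ G.E (K1 = 89.2 M⁻¹, k1 = 0.0796 M⁻¹ min⁻¹)
    G ⇌ L (K2 = 2.7, k2 = 0.365 min⁻¹)
    E + L ⇌ E.L (K3 = 6.29 M⁻¹, k3 = 0.459 M⁻¹ min⁻¹)

- which of these there is most of at the end, counted by the G in it, north-west (L / G.E / E.L / G)
- which of these there is most of at the end, counted by the G in it, south (L / G.E / E.L / G)
- which of these there is most of at the end, counted by the G in it, south-east (L / G.E / E.L / G)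
- the largest of these amounts at the end, in percent of the G charged, north-west
- the largest of these amounts at the end, in percent of the G charged, south
- the largest of these amounts at the end, in percent of the G charged, south-east

1. In north-west, G leaves towards G.E with the rate constant of G + E times [E] as charged, 0.0398 min⁻¹, and towards L with 0.365 min⁻¹. A first guess at the share lost to G.E is 9.83%.

2. But L can come back. In north-west, with E as charged, L returns to G with 0.135 min⁻¹ and goes on to E.L with 0.230 min⁻¹, so 37.1% of it meets the same fork again. That raises the north-west figure to 14.8%. This is the figure to carry: the leak share, the rate towards G.E over that rate plus the rate towards L times the share of L that goes on to E.L. South gives 17.1% and south-east 20.0%.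

3. Now the large part. The pool divides among G, L and E.L as 1 : 2.7 : 2.7 times the constant of E + L times [E]. But [E] falls as E is used, so take the middle of its possible range: 0.400 M in north-west, 0.550 M in south and 0.750 M in south-east. In the same order, E.L then holds 64.7%, 71.6% and 77.5% of the pool.

4. That assumes the pool has finished dividing, and you should doubt it. In north-west, L has a half-life of 3.0 min by the forward rate of E + L, with E as charged, and 12 min is 4.00 such half-lives. Treat that step as pseudo-first-order at the middle [E]; the finished fractions are 89.0% in north-west, 95.2% in south and 98.4% in south-east.

5. My E.L, as pool after the leak times share times finished fraction, is 49.1% in north-west, 56.5% in south and 61.0% in south-east.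

The forecast names E.L, E.L and E.L, at 50%, 57% and 64%, on these grounds: “G and L equilibrate within a few minutes and L drains to E.L”. We part most in south-east, where it stands at 64% and I at 61.0%.

The flask gives E.L at 48.8% in north-west, E.L at 54.4% in south and E.L at 58.7% in south-east, so the forecast is 5.3 percentage points high in south-east. In south-east G.E stands at 18.8%, while the forecast's words put G.E at about 13–16% of the G. The leak share times the finished fraction gives 19.7% for G.E in south-east.

Now take the south flask with E cut to 0.16 M, which makes E the limiting reagent. With E as charged its leak share is 9.02%; the middle of the range of [E] is 0.0800 M, the finished fraction 35.6%, and the reckoning gives G.E as 3.21%. At the end this computed flask holds 4.58% of G.E, with L in front at 52.5%.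

Its constants were drawn at random within sensible limits; the run is a simulation.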